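TBS = tert-butyldimethylsilyl. Flavanone numbering is used for the ring system (O1, C2, C3, C4, C4a–C8a; ring B C1′–C6′; side chain C1″–C4″).

## Analysis of the target

The target 17 is a flavanone. A resorcinol-type ring A is fused to a dihydropyranone ring C (O1, C2, C3, C4=O), with a catechol ring B on C2, a free hydroxyl on C7, and an (E)-4-hydroxy-3-methylbut-2-enyl chain on C8, the ring-A carbon between C7 and the O1-bearing C8a. There is one stereocentre, C2, which is S (O1 > C1′ > C3 > H), and one stereogenic double bond, C2″=C3″, which is E (CH2OH trans to the ring-bearing CH2); the two are remote and independent. C2 is the weak point, because its C2–O1 bond is β to the C4 ketone: base, or hot acid, opens ring C by retro-oxa-Michael reaction to an achiral ring-opened enone and recloses it without control. The catechol is easily oxidised, the primary allylic alcohol ionises in strong acid and sits beside the C7 phenol, and four hydroxyl groups must be freed at the end without base, strong acid or hydrogenation. The difficulties are therefore to set a lone benzylic ether stereocentre with no neighbour to relay from, to place the chain on C8 and not C6, and to secure the E alkene with its allylic oxygen. The strategy rests on ring C being stitched from two pieces by only two bonds, O1–C2 and C3–C4. C4, C4a, C8a and O1 are the carbonyl carbon, two ring carbons and phenol oxygen of a salicylaldehyde; C2–C3 is the vinyl group of a styrene carrying ring B. Ring C is thus the adduct of an ortho-quinone methide (O1=C8a–C4a=C4) and an electron-rich alkene, with C4 arriving oxygenated if the methide carbon bears an alkoxy group and C2 created in the bond-forming event, where a chiral acid can act.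

## Retrosynthetic reasoning

**17 ⇒ 16.** Only O–Si bonds are cut in the last step, with all three phenols of 16 masked as aryl silyl ethers. Ester or alkyl protecting groups would need base, strong acid or hydrogenation for removal. Base would open the C2–O1 bond, strong acid would ionise the allylic alcohol next to the C7 oxygen, and hydrogenation would reduce the alkene. The forward step has to be a buffered, non-basic desilylation.

**16 ⇒ 15 ⇒ 13 + 14.** The allylic alcohol is taken back to the conjugated aldehyde 15, and the C2″=C3″ bond is cut as a cross-metathesis between the C8 allyl group of 13 and 14. Cutting here leaves a plain allyl group on ring A during ring-C formation. A trisubstituted alkene ortho to the phenol oxygen would compete with 8 for the cation and would cyclise under acid. The E geometry comes from the thermodynamic preference of the conjugated enal. The forward steps must achieve metathesis at an allyl group flanked by two ortho substituents, and reduction of the formyl group of 15 without touching the C4 ketone.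

**13 ⇒ 12 ⇒ 11.** The C4 ketone is traced back through the benzylic alcohol 12 to the benzylic methyl ether 11. The cycloaddition delivers C4 at the alcohol oxidation level, so its configuration need not be controlled and both epimers converge on 13. The forward steps are an acid-mediated exchange of the methoxy group for hydroxyl and a mild oxidation, neither of which touches C2.

**11 ⇒ 5 + 8.** This is the central disconnection, cutting O1–C2 and C3–C4 of ring C. Aldehyde 5 supplies C4, ring A and O1, and styrene 8 supplies C2, C3 and ring B. Acetal 9, formed in the flask from 5, is ionised by a chiral Brønsted acid to the methoxy-substituted ortho-quinone methide 10 (as its protonated, ion-paired form), which adds 8 in a formal [4+2] sense. One step gives the ring, both bonds and the stereocentre, from two fragments that are each a few steps from commodity phenols. The forward reaction has to put the aryl group on C2, prefer the styrene over the allyl group, and differentiate the faces so that C2 is S.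

**5 ⇒ 4 ⇒ 3 ⇒ 1 + 2.** The C8–C1″ bond is cut as a sigmatropic shift of an O-allyl group. In 3 the allyl ether sits on the oxygen that becomes the C7 oxygen, and rearrangement moves it to the carbon between the two oxygens, which is C8 of the flavanone. The regiochemistry of the chain is thus settled before ring C exists. The two phenols of 1 and of 4 differ because one is hydrogen-bonded to the formyl group, which allows selective O-allylation and later selective silylation. The free ortho hydroxyl of 5 is the one needed to form 10.

**8 ⇒ 7 ⇒ 6.** The vinyl group is cut at its double bond (carbonyl methylenation), and the catechol of 6 is silylated first. The para silyloxy group makes the alkene terminus of 8 nucleophilic.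

## Alternatives that were turned down

**Alternative 1:** Ring A, not ring C, is taken apart, at C4a–C5 and C8–C8a.
- Precursors: the (2S)-2-aryl-5-(phenylsulfinyl)-2,3-dihydropyran-4-one A1, which already holds ring C, ring B and C2, and the 1-methoxy-3-silyloxy diene A2, whose nucleophilic terminus carries the silyl-protected side chain.
- Forward key step: A2 adds across the sulfinyl-activated C5=C6 bond of A1 in a Diels–Alder reaction; thermal loss of the sulfinyl and methoxy groups aromatises the new ring to the 7-hydroxyflavanone A3.
- For it: C2 would come from a well-established catalytic asymmetric hetero-Diels–Alder route to dihydropyranones. The C4 ketone never has to be made by oxidation, the E side chain is in place, and A3 is one desilylation from 17. On stereochemical certainty and on the number of steps after ring formation it is stronger than the chosen route.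
- Against it: A2 is a 4-substituted diene with a skipped, doubly allylic CH2 and two alkene geometries to control, and making it would take more steps than all of fragment 5. The dienophile is the enol-ether alkene of a vinylogous ester, electron-rich even with the sulfinyl group, and must accept the substituted diene terminus at C6, its most hindered carbon. The heating for cycloaddition and two eliminations acts on a ring whose C2–O1 bond is already β to a carbonyl.
- Comparison: the risk is spread over diene synthesis, cycloaddition and aromatisation. The chosen strategy offers fragment syntheses of three and two steps and concentrates the uncertainty in one bond-forming step.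

**Alternative 2:** Ring C is cut at O1–C8a, an aryl–oxygen bond.
- Precursor: the 1-(2-fluoroaryl)-3-arylpropane-1,3-diol A4, with the future C2 carbinol S and fluorine on the future C8a.
- Forward key step: a strong amide base forms the C2 alkoxide, which attacks C8a with loss of the fluorine substituent and gives the flavan-4-ol A5 as both C4 epimers.
- For it: the C2–O bond is never broken, so a carbinol from reliable asymmetric reduction or aldol chemistry keeps its configuration through the closure. C4 arrives as an alcohol ready for oxidation. In stereochemical security this is the strongest of the four.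
- Against it: the fluorinated carbon of A4 has no electron-withdrawing group ortho or para and is flanked by two ortho substituents, so the substitution needs forcing conditions. Under those conditions the doubly activated benzylic/allylic CH2 of the side chain can be deprotonated and the alkene moved into conjugation. The 2-fluoro-3-alkyl-4-alkoxyaryl building block takes several steps of directed metalation. The phenols of A5 are methoxymethyl ethers, whose acidic removal exposes the allylic alcohol beside the C7 phenol to ionisation and cyclisation.
- Comparison: it is the longer route, building ring C one bond per step. The chosen route forms both ring bonds in one operation and ends with a deprotection that is neither basic nor strongly acidic.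

**Alternative 3:** Ring C is cut at C4–C4a.
- Precursor: the (S)-3-aryl-3-aryloxypropanoic acid A6, in which O1–C2 is already in place.
- Forward key step: activation of the carboxyl group as a mixed anhydride lets the acyl carbon attack ring A ortho to the ether oxygen, giving flavanone A7.
- For it: the regiochemistry is unambiguous, since the only free position ortho to O1 is also para to the C7 silyloxy group. The ketone forms directly, saving the hydrolysis and oxidation at C4. C2 comes from an established asymmetric reduction and not from a new catalytic reaction. On these points it is stronger.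
- Against it: the stereocentre must be carried into A6 by etherification of a benzylic alcohol with a hindered, ortho-substituted phenol, a substitution with carbocation character that tends to leak configuration. Under the acidic acylation conditions the same benzylic C–O bond can ionise, or the aryloxy group can leave by β-elimination, which is why ring B must be deactivated as a diacetate. Those acetates then need base or nucleophiles for removal on a flavanone, the very conditions that open ring C. The allyl group is also exposed to the acylating species.
- Comparison: the step count to 17 is similar, since the same metathesis and reduction end game follows A7. But C2 is at risk at three stages and not one, and the chosen route keeps silyl ethers on all phenols throughout.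

Key step: step 6

Assumption (remark on the chemistry): the sense of induction of the chiral phosphoramide cannot be derived from precedent. The catalyst enantiomer that proves to favour the 2S series is the one to be used.

## Route

Step 1
Reactants: 1 2,4-dihydroxybenzaldehyde; 2 allyl bromide
Product: 3 4-(allyloxy)-2-hydroxybenzaldehyde
Conditions: 2 (1.05 equiv), KHCO3 (1.2 equiv), MeCN, 60 °C
Reagents that add atoms: none
Why: Williamson ether synthesis; the 4-OH is the more acidic phenol (para to the formyl group) and is free, whereas the 2-OH is tied up in a hydrogen bond to the carbonyl, so a weak base should alkylate O4 only.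

Step 2
Reactants: 3 4-(allyloxy)-2-hydroxybenzaldehyde
Product: 4 3-allyl-2,4-dihydroxybenzaldehyde
Conditions: PhNEt2, 200 °C, sealed tube
Reagents that add atoms: none
Why: Aromatic Claisen rearrangement ([3,3]-sigmatropic shift, then tautomerisation); in ortho-hydroxyaryl carbonyl compounds the chelate ring fixes more double-bond character in C3–C4 than in C4–C5, so the allyl group should migrate mainly to C3, the carbon between the two oxygens.

Step 3
Reactants: 4 3-allyl-2,4-dihydroxybenzaldehyde
Product: 5 3-allyl-4-(tert-butyldimethylsilyloxy)-2-hydroxybenzaldehyde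
Conditions: TBSCl (1.05 equiv), imidazole, DMF, 0 °C
Reagents that add atoms: tert-butyldimethylsilyl chloride, CC(C)(C)[Si](C)(C)Cl
Why: Silyl ether formation; the chelated 2-OH is a poor nucleophile, so one equivalent of silyl chloride should go to O4 and leave the ortho hydroxyl free for the key step.

Step 4
Reactants: 6 3,4-dihydroxybenzaldehyde
Product: 7 3,4-bis(tert-butyldimethylsilyloxy)benzaldehyde
Conditions: TBSCl (2.4 equiv), imidazole, DMF, rt
Reagents that add atoms: tert-butyldimethylsilyl chloride, CC(C)(C)[Si](C)(C)Cl
Why: Exhaustive silylation of a catechol; it masks the oxidisable diol with groups that can be removed later without base.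

Step 5
Reactants: 7 3,4-bis(tert-butyldimethylsilyloxy)benzaldehyde
Product: 8 3,4-bis(tert-butyldimethylsilyloxy)styrene
Conditions: Ph3PCH3Br, KOtBu, THF, 0 °C → rt
Reagents that add atoms: methyltriphenylphosphonium bromide, C[P+](c1ccccc1)(c1ccccc1)c1ccccc1.[Br-]
Why: Wittig methylenation of an aromatic aldehyde; the non-stabilised ylide does not attack aryl silyl ethers, and the styrene is used soon after preparation to avoid polymerisation.

Step 6
Reactants: 5 3-allyl-4-(tert-butyldimethylsilyloxy)-2-hydroxybenzaldehyde; 8 3,4-bis(tert-butyldimethylsilyloxy)styrene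
Product: 11 (2S)-8-allyl-7-(tert-butyldimethylsilyloxy)-2-[3,4-bis(tert-butyldimethylsilyloxy)phenyl]-4-methoxychroman (both C4 epimers), via dimethyl acetal 9 (not isolated), via methoxy ortho-quinone methide 10 (not isolated)
Conditions: HC(OMe)3 (1.5 equiv), 3,3′-bis(2,4,6-triisopropylphenyl)-1,1′-binaphthyl-2,2′-diyl N-triflylphosphoramide (5 mol%, enantiomer as required for (2S)-11), 5 Å MS, toluene, −40 °C, slow addition of 8 (1.5 equiv)
Reagents that add atoms: trimethyl orthoformate, COC(OC)OC
Why: Proposed new method: the acid should convert 5 and the orthoformate into acetal 9 and ionise it, with loss of methanol, to the O-methyl oxocarbenium ion that is the protonated form of 10, a cation stabilised by the ortho oxygen and the para silyloxy group and held by the phosphoramide anion through ion pairing and a hydrogen bond to the phenolic O–H. The CH2 terminus of 8, made nucleophilic by the para silyloxy group, should attack the methide carbon (C3–C4), and the ring-A oxygen then collapses on the C2 benzylic cation (O1–C2), so that ring C is closed in an intermolecular oxa-[4+2] mode (inverse-electron-demand hetero-Diels–Alder, asynchronous or stepwise with a final six-membered cation–oxygen recombination). The closest known reaction types are the chiral Brønsted acid-catalysed [4+2] additions of styrenes to ortho-quinone methides generated from ortho-hydroxybenzylic alcohols and the racemic acid-catalysed union of salicylaldehydes, orthoformates and alkenes to 4-alkoxychromans; the enantioselective variant with an alkoxy-substituted methide is the new element. C2 is to be set by the chiral anion, whose 3,3′-aryl groups shield one face of the bound heterodiene; since the alkene adds suprafacially, the face chosen at C4 together with the cis/trans preference of the closure fixes C2, so both have to be high. C4 itself needs no control and may epimerise by re-ionisation without harm, because it is oxidised later. Regioselectivity (aryl on C2) follows from the polarity of 8, and chemoselectivity for the styrene over the C8 allyl group from the much lower nucleophilicity of a monosubstituted alkene. A strongly acidic, confined N-triflyl phosphoramide is chosen because a plain phosphoric acid is unlikely to ionise the acetal at −40 °C, and the low temperature and the sieves, which take up methanol, are meant to spare the aryl silyl ethers and the styrene and to keep O1–C2 from reopening.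

Step 7
Reactants: 11 (2S)-8-allyl-7-(tert-butyldimethylsilyloxy)-2-[3,4-bis(tert-butyldimethylsilyloxy)phenyl]-4-methoxychroman (both C4 epimers)
Product: 12 (2S)-8-allyl-7-(tert-butyldimethylsilyloxy)-2-[3,4-bis(tert-butyldimethylsilyloxy)phenyl]chroman-4-ol (both C4 epimers)
Conditions: TsOH·H2O (10 mol%), THF/H2O 4:1, 0 °C → rt
Reagents that add atoms: water, O
Why: Acid-catalysed SN1 solvolysis of a doubly activated benzylic methyl ether: ionisation at C4 gives a cation stabilised by O1 and the C7 silyloxy group, and water in large excess should trap it. Aryl silyl ethers tolerate dilute sulfonic acid at room temperature, and C2 is not involved.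

Step 8
Reactants: 12 (2S)-8-allyl-7-(tert-butyldimethylsilyloxy)-2-[3,4-bis(tert-butyldimethylsilyloxy)phenyl]chroman-4-ol (both C4 epimers)
Product: 13 (2S)-8-allyl-7-(tert-butyldimethylsilyloxy)-2-[3,4-bis(tert-butyldimethylsilyloxy)phenyl]chroman-4-one
Conditions: Dess–Martin periodinane (1.3 equiv), pyridine, CH2Cl2, 0 °C → rt
Reagents that add atoms: none
Why: Dess–Martin oxidation of a secondary benzylic alcohol; both C4 epimers converge on one ketone. The buffered, non-basic conditions leave the terminal alkene and the aryl silyl ethers alone and give no opening for retro-oxa-Michael cleavage at C2.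

Step 9
Reactants: 13 (2S)-8-allyl-7-(tert-butyldimethylsilyloxy)-2-[3,4-bis(tert-butyldimethylsilyloxy)phenyl]chroman-4-one; 14 methacrolein
Product: 15 (2E)-4-[(2S)-7-(tert-butyldimethylsilyloxy)-2-[3,4-bis(tert-butyldimethylsilyloxy)phenyl]-4-oxochroman-8-yl]-2-methylbut-2-enal
Conditions: 14 (10 equiv), second-generation Hoveyda–Grubbs catalyst (H2IMes)Cl2Ru=CH(2-iPrOC6H4) (5 mol%), 1,4-benzoquinone (10 mol%), CH2Cl2, 40 °C
Reagents that add atoms: none
Why: Olefin cross-metathesis between a terminal alkene and an electron-poor 1,1-disubstituted alkene that does not homodimerise; the conjugated trisubstituted enal should form as the thermodynamically preferred E isomer (formyl trans to the ring-bearing CH2). Benzoquinone suppresses Ru–H-mediated migration of the allyl double bond.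

Step 10
Reactants: 15 (2E)-4-[(2S)-7-(tert-butyldimethylsilyloxy)-2-[3,4-bis(tert-butyldimethylsilyloxy)phenyl]-4-oxochroman-8-yl]-2-methylbut-2-enal
Product: 16 (2S)-7-(tert-butyldimethylsilyloxy)-2-[3,4-bis(tert-butyldimethylsilyloxy)phenyl]-8-[(2E)-4-hydroxy-3-methylbut-2-en-1-yl]chroman-4-one
Conditions: NaBH4 (1.0 equiv), EtOH/CH2Cl2 1:2, −78 °C; AcOH quench at −78 °C
Reagents that add atoms: none
Why: Chemoselective 1,2-reduction: at −78 °C an aldehyde reacts with NaBH4 far faster than a ketone, and the C4 carbonyl is further deactivated as a vinylogous ester by O1 and the C7 oxygen. The alkene geometry and C2 are untouched.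

Step 11
Reactants: 16 (2S)-7-(tert-butyldimethylsilyloxy)-2-[3,4-bis(tert-butyldimethylsilyloxy)phenyl]-8-[(2E)-4-hydroxy-3-methylbut-2-en-1-yl]chroman-4-one
Product: 17 (2S)-2-(3,4-dihydroxyphenyl)-7-hydroxy-8-[(2E)-4-hydroxy-3-methylbut-2-en-1-yl]chroman-4-one
Conditions: HF·pyridine, pyridine, THF, 0 °C → rt, under argon
Reagents that add atoms: none
Why: Fluoride-mediated cleavage of three aryl silyl ethers under buffered, weakly acidic conditions; a basic fluoride source is avoided because phenoxide base would open ring C by retro-oxa-Michael reaction and scramble C2. The allylic alcohol and the catechol tolerate these conditions at 0 °C.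

## Compound list

1 | 2,4-dihydroxybenzaldehyde | O=Cc1ccc(O)cc1O | starting material
2 | allyl bromide | C=CCBr | starting material
3 | 4-(allyloxy)-2-hydroxybenzaldehyde | C=CCOc1ccc(C=O)c(O)c1 | intermediate
4 | 3-allyl-2,4-dihydroxybenzaldehyde | C=CCc1c(O)ccc(C=O)c1O | intermediate
5 | 3-allyl-4-(tert-butyldimethylsilyloxy)-2-hydroxybenzaldehyde | C=CCc1c(O[Si](C)(C)C(C)(C)C)ccc(C=O)c1O | intermediate
6 | 3,4-dihydroxybenzaldehyde | O=Cc1ccc(O)c(O)c1 | starting material
7 | 3,4-bis(tert-butyldimethylsilyloxy)benzaldehyde | O=Cc1ccc(O[Si](C)(C)C(C)(C)C)c(O[Si](C)(C)C(C)(C)C)c1 | intermediate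
8 | 3,4-bis(tert-butyldimethylsilyloxy)styrene | C=Cc1ccc(O[Si](C)(C)C(C)(C)C)c(O[Si](C)(C)C(C)(C)C)c1 | intermediate
9 | 2-allyl-3-(tert-butyldimethylsilyloxy)-6-(dimethoxymethyl)phenol (dimethyl acetal of 5, not isolated) | C=CCc1c(O[Si](C)(C)C(C)(C)C)ccc(C(OC)OC)c1O | intermediate
10 | 2-allyl-3-(tert-butyldimethylsilyloxy)-6-(methoxymethylidene)cyclohexa-2,4-dien-1-one (methoxy ortho-quinone methide, not isolated) | COC=C1C=CC(O[Si](C)(C)C(C)(C)C)=C(CC=C)C1=O | intermediate
11 | (2S)-8-allyl-7-(tert-butyldimethylsilyloxy)-2-[3,4-bis(tert-butyldimethylsilyloxy)phenyl]-4-methoxychroman, both C4 epimers | C=CCc1c(O[Si](C)(C)C(C)(C)C)ccc2c1O[C@H](c1ccc(O[Si](C)(C)C(C)(C)C)c(O[Si](C)(C)C(C)(C)C)c1)CC2OC | intermediate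
12 | (2S)-8-allyl-7-(tert-butyldimethylsilyloxy)-2-[3,4-bis(tert-butyldimethylsilyloxy)phenyl]chroman-4-ol, both C4 epimers | C=CCc1c(O[Si](C)(C)C(C)(C)C)ccc2c1O[C@H](c1ccc(O[Si](C)(C)C(C)(C)C)c(O[Si](C)(C)C(C)(C)C)c1)CC2O | intermediate
13 | (2S)-8-allyl-7-(tert-butyldimethylsilyloxy)-2-[3,4-bis(tert-butyldimethylsilyloxy)phenyl]chroman-4-one | C=CCc1c(O[Si](C)(C)C(C)(C)C)ccc2c1O[C@H](c1ccc(O[Si](C)(C)C(C)(C)C)c(O[Si](C)(C)C(C)(C)C)c1)CC2=O | intermediate
14 | methacrolein (2-methylprop-2-enal) | CC(=C)C=O | starting material
15 | (2E)-4-[(2S)-7-(tert-butyldimethylsilyloxy)-2-[3,4-bis(tert-butyldimethylsilyloxy)phenyl]-4-oxochroman-8-yl]-2-methylbut-2-enal | C/C(=C\Cc1c(O[Si](C)(C)C(C)(C)C)ccc2c1O[C@H](c1ccc(O[Si](C)(C)C(C)(C)C)c(O[Si](C)(C)C(C)(C)C)c1)CC2=O)C=O | intermediate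
16 | (2S)-7-(tert-butyldimethylsilyloxy)-2-[3,4-bis(tert-butyldimethylsilyloxy)phenyl]-8-[(2E)-4-hydroxy-3-methylbut-2-en-1-yl]chroman-4-one | C/C(=C\Cc1c(O[Si](C)(C)C(C)(C)C)ccc2c1O[C@H](c1ccc(O[Si](C)(C)C(C)(C)C)c(O[Si](C)(C)C(C)(C)C)c1)CC2=O)CO | intermediate
17 | (2S)-2-(3,4-dihydroxyphenyl)-7-hydroxy-8-[(2E)-4-hydroxy-3-methylbut-2-en-1-yl]chroman-4-one (CNP0205253.1) | C/C(=C\Cc1c(O)ccc2c1O[C@H](c1ccc(O)c(O)c1)CC2=O)CO | target

## Step count and least certain steps

Total step count: 11. Longest linear sequence: 9 steps (1 → 3 → 4 → 5 → 11 → 12 → 13 → 15 → 16 → 17, that is steps 1, 2, 3, 6, 7, 8, 9, 10 and 11); the styrene branch (steps 4 and 5) joins at step 6.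

**The key step (step 6, proposed new method).**
- Most likely failure: poor facial selectivity. The silyloxy styrene offers the catalyst no hydrogen-bond handle, so the ion pair that decides C2 may be loose.
- Further processes that may interfere: acid-induced oligomerisation of the styrene; loss of the C7 silyl group from the para-silyloxy-stabilised cation; and erosion of C2 through reversible ionisation of O1–C2 after ring closure.
- Fallback (known chemistry, sets out from 5 and 8, comes back at 13): the same three components are combined with an achiral acid catalyst (Sc(OTf)3 or TfOH, trimethyl orthoformate, CH2Cl2). This known racemic reaction should give the racemic 8-allyl-4-methoxyflavan tris(TBS) ether F1. F1 is hydrolysed as in step 7 to the racemic flavan-4-ol F2 and oxidised as in step 8 to the racemic flavanone F3. F3 is then resolved by asymmetric transfer hydrogenation under kinetic resolution: RuCl(p-cymene)[(R,R)-TsDPEN] or its mirror image, whichever consumes the 2R ketone, HCO2H/Et3N, stopped near half conversion. The reduced (2R,4R)-cis-flavan-4-ol F4 is separated by chromatography and the unreacted 2S ketone is 13.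

**Step 7 (methoxy to hydroxyl exchange at C4).**
- Most likely failure: loss of a proton from the C4 cation toward the C3=C4 alkene instead of capture by water. Slow cleavage of aryl silyl ethers, or ionisation at C2, may occur if the acid has to be strengthened.
- Fallback (sets out from 11, comes back at 13, no new compound): the hydrolysis and oxidation pair is replaced by one oxidative step, DDQ in CH2Cl2/pH 7 buffer at 0 °C. Hydride abstraction from C4 gives the oxocarbenium ion, and hydration with loss of methanol gives ketone 13 directly. C4–H is the most electron-rich benzylic C–H, activated by O1, the C7 silyloxy group and its own methoxy group.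

**Step 9 (cross-metathesis).**
- Most likely failure: slow turnover at an allyl group flanked by two ortho substituents, which gives time for double-bond migration into conjugation with ring A and for homodimerisation.
- Fallback (sets out from 13, comes back at 15): the terminal alkene is cleaved with OsO4 (cat.), NaIO4 and 2,6-lutidine in dioxane/H2O to the arylacetaldehyde 2-[(2S)-7-(tert-butyldimethylsilyloxy)-2-[3,4-bis(tert-butyldimethylsilyloxy)phenyl]-4-oxochroman-8-yl]acetaldehyde F5. F5 is then condensed with the stabilised ylide 2-(triphenylphosphoranylidene)propanal in toluene at 80 °C. This Wittig reaction is E-selective and does not touch the deactivated C4 ketone, and it should give 15.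

**Step 10 (aldehyde reduction beside the C4 ketone).**
- Most likely failure: over-reduction at C4, or some conjugate reduction of the enal, if the difference in rate between the two carbonyl groups is smaller than expected.
- Fallback (sets out from 15, comes back at 17): both carbonyl groups are reduced on purpose with excess NaBH4 in MeOH/THF at 0 °C to the diol (2S)-7-(tert-butyldimethylsilyloxy)-2-[3,4-bis(tert-butyldimethylsilyloxy)phenyl]-8-[(2E)-4-hydroxy-3-methylbut-2-en-1-yl]chroman-4-ol F6. The primary allylic hydroxyl is silylated selectively (TBSCl, imidazole, CH2Cl2, −20 °C) to the tetrakis(TBS) flavan-4-ol F7. The remaining benzylic alcohol is oxidised with Dess–Martin periodinane to the tetrakis(TBS) flavanone F8. The conditions of step 11 then remove all four silyl groups and give 17.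

## Further compounds

F1 | step 6 | racemic 8-allyl-7-(tert-butyldimethylsilyloxy)-2-[3,4-bis(tert-butyldimethylsilyloxy)phenyl]-4-methoxychroman | C=CCc1c(O[Si](C)(C)C(C)(C)C)ccc2c1OC(c1ccc(O[Si](C)(C)C(C)(C)C)c(O[Si](C)(C)C(C)(C)C)c1)CC2OC
F2 | step 6 | racemic 8-allyl-7-(tert-butyldimethylsilyloxy)-2-[3,4-bis(tert-butyldimethylsilyloxy)phenyl]chroman-4-ol | C=CCc1c(O[Si](C)(C)C(C)(C)C)ccc2c1OC(c1ccc(O[Si](C)(C)C(C)(C)C)c(O[Si](C)(C)C(C)(C)C)c1)CC2O
F3 | step 6 | racemic 8-allyl-7-(tert-butyldimethylsilyloxy)-2-[3,4-bis(tert-butyldimethylsilyloxy)phenyl]chroman-4-one | C=CCc1c(O[Si](C)(C)C(C)(C)C)ccc2c1OC(c1ccc(O[Si](C)(C)C(C)(C)C)c(O[Si](C)(C)C(C)(C)C)c1)CC2=O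
F4 | step 6 | (2R,4R)-8-allyl-7-(tert-butyldimethylsilyloxy)-2-[3,4-bis(tert-butyldimethylsilyloxy)phenyl]chroman-4-ol (cis) | C=CCc1c(O[Si](C)(C)C(C)(C)C)ccc2c1O[C@@H](c1ccc(O[Si](C)(C)C(C)(C)C)c(O[Si](C)(C)C(C)(C)C)c1)C[C@H]2O
F0 | step 7 | none | none
F5 | step 9 | 2-[(2S)-7-(tert-butyldimethylsilyloxy)-2-[3,4-bis(tert-butyldimethylsilyloxy)phenyl]-4-oxochroman-8-yl]acetaldehyde | O=CCc1c(O[Si](C)(C)C(C)(C)C)ccc2c1O[C@H](c1ccc(O[Si](C)(C)C(C)(C)C)c(O[Si](C)(C)C(C)(C)C)c1)CC2=O
F6 | step 10 | (2S)-7-(tert-butyldimethylsilyloxy)-2-[3,4-bis(tert-butyldimethylsilyloxy)phenyl]-8-[(2E)-4-hydroxy-3-methylbut-2-en-1-yl]chroman-4-ol, both C4 epimers | C/C(=C\Cc1c(O[Si](C)(C)C(C)(C)C)ccc2c1O[C@H](c1ccc(O[Si](C)(C)C(C)(C)C)c(O[Si](C)(C)C(C)(C)C)c1)CC2O)CO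
F7 | step 10 | (2S)-7-(tert-butyldimethylsilyloxy)-2-[3,4-bis(tert-butyldimethylsilyloxy)phenyl]-8-[(2E)-4-(tert-butyldimethylsilyloxy)-3-methylbut-2-en-1-yl]chroman-4-ol, both C4 epimers | C/C(=C\Cc1c(O[Si](C)(C)C(C)(C)C)ccc2c1O[C@H](c1ccc(O[Si](C)(C)C(C)(C)C)c(O[Si](C)(C)C(C)(C)C)c1)CC2O)CO[Si](C)(C)C(C)(C)C
F8 | step 10 | (2S)-7-(tert-butyldimethylsilyloxy)-2-[3,4-bis(tert-butyldimethylsilyloxy)phenyl]-8-[(2E)-4-(tert-butyldimethylsilyloxy)-3-methylbut-2-en-1-yl]chroman-4-one | C/C(=C\Cc1c(O[Si](C)(C)C(C)(C)C)ccc2c1O[C@H](c1ccc(O[Si](C)(C)C(C)(C)C)c(O[Si](C)(C)C(C)(C)C)c1)CC2=O)CO[Si](C)(C)C(C)(C)C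
A1 | alternative 1 | (2S)-2-[3,4-bis(tert-butyldimethylsilyloxy)phenyl]-5-(phenylsulfinyl)-2,3-dihydro-4H-pyran-4-one | O=C1C[C@@H](c2ccc(O[Si](C)(C)C(C)(C)C)c(O[Si](C)(C)C(C)(C)C)c2)OC=C1S(=O)c1ccccc1
A2 | alternative 1 | (6E)-8-(tert-butyldimethylsilyloxy)-1-methoxy-7-methyl-3-(trimethylsilyloxy)octa-1,3,6-triene | COC=CC(O[Si](C)(C)C)=CC/C=C(\C)CO[Si](C)(C)C(C)(C)C
A3 | alternative 1 | (2S)-2-[3,4-bis(tert-butyldimethylsilyloxy)phenyl]-8-[(2E)-4-(tert-butyldimethylsilyloxy)-3-methylbut-2-en-1-yl]-7-hydroxychroman-4-one | C/C(=C\Cc1c(O)ccc2c1O[C@H](c1ccc(O[Si](C)(C)C(C)(C)C)c(O[Si](C)(C)C(C)(C)C)c1)CC2=O)CO[Si](C)(C)C(C)(C)C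
A4 | alternative 2 | (3S)-3-[3,4-bis(methoxymethoxy)phenyl]-1-{3-[(2E)-4-(tert-butyldimethylsilyloxy)-3-methylbut-2-en-1-yl]-2-fluoro-4-(methoxymethoxy)phenyl}propane-1,3-diol, both C1 epimers | C/C(=C\Cc1c(OCOC)ccc(C(O)C[C@H](O)c2ccc(OCOC)c(OCOC)c2)c1F)CO[Si](C)(C)C(C)(C)C
A5 | alternative 2 | (2S)-2-[3,4-bis(methoxymethoxy)phenyl]-8-[(2E)-4-(tert-butyldimethylsilyloxy)-3-methylbut-2-en-1-yl]-7-(methoxymethoxy)chroman-4-ol, both C4 epimers | C/C(=C\Cc1c(OCOC)ccc2c1O[C@H](c1ccc(OCOC)c(OCOC)c1)CC2O)CO[Si](C)(C)C(C)(C)C
A6 | alternative 3 | (3S)-3-[2-allyl-3-(tert-butyldimethylsilyloxy)phenoxy]-3-(3,4-diacetoxyphenyl)propanoic acid | C=CCc1c(O[Si](C)(C)C(C)(C)C)cccc1O[C@H](c1ccc(OC(C)=O)c(OC(C)=O)c1)CC(=O)O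
A7 | alternative 3 | (2S)-8-allyl-7-(tert-butyldimethylsilyloxy)-2-(3,4-diacetoxyphenyl)chroman-4-one | C=CCc1c(O[Si](C)(C)C(C)(C)C)ccc2c1O[C@H](c1ccc(OC(C)=O)c(OC(C)=O)c1)CC2=O
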